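**Retrosynthetic overview**
- The target is a flavanone (naringenin) and a flavone (apigenin) joined C3–C8'', with the sulfate on O7''. The strategy rests on one feature: flavanone C3 (ring C, alpha to the C4 ketone) is bonded to flavone C8'' (ring A), the carbon ortho to O7'', the sulfated oxygen.
- Late stage: the benzyl ethers are removed last; the C4 ketone comes from an exocyclic C4=CH2 by oxidative cleavage; the sulfate goes onto the 7''-phenol that the key step sets free.
- Key disconnection: C3–C8'' by aromatic Claisen rearrangement of an O7''–CH2–C4=C3 allyl aryl ether, made by Mitsunobu union of 4'-O-benzylapigenin with a (2R)-2-aryl-2H-chromen-4-ylmethanol.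
- The chromenylmethanol comes from (2R)-tri-O-benzylnaringenin (enol triflate, carbonylation, reduction), which comes from enantioselective conjugate arylation of 5,7-bis(benzyloxy)chromone.
- Ring order: the flavone pyranone ring and the chromone pyranone ring are each closed first from 2',4',6'-trihydroxyacetophenone; arylation turns the chromone into the flavanone ring system; no ring is formed afterwards.

Key step: step 9

Remark on step 4: the (S)-pyridine-oxazoline ligand is assumed to give (2R)-9, by analogy with its facial preference on cyclic enones; if the sense is the opposite, the (R)-ligand is used and nothing else changes.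
Remark on the sulfate: it is carried as the triethylammonium salt, and the free hydrogen sulfate drawn for the target is liberated cold in the last operation, because aryl hydrogen sulfates hydrolyse under their own acidity.

**Step 1**
Reactants: 1 2',4',6'-trihydroxyacetophenone (dried); 2 4-(benzyloxy)benzoyl chloride
Product: 4 4'-O-benzylapigenin (2-[4-(benzyloxy)phenyl]-5,7-dihydroxy-4H-chromen-4-one), via 1,3-diketone 3 (not isolated)
Conditions: LiN(SiMe3)2 (4.2 equiv), THF, −78 to −10 °C; 2, −78 °C to rt; aq. HCl; then AcOH, cat. H2SO4, 95 °C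
Reagents that add atoms: none
Why: Baker–Venkataraman-type C-aroylation of the lithium polyanion (the ketone enolate is its most nucleophilic site) gives the 1,3-diketone, and acid-catalysed cyclodehydration closes the flavone pyranone ring.

**Step 2**
Reactants: 1 2',4',6'-trihydroxyacetophenone
Product: 5 1-[2,4-bis(benzyloxy)-6-hydroxyphenyl]ethanone
Conditions: BnBr (2.05 equiv), K2CO3, DMF, rt
Reagents that add atoms: benzyl bromide, BrCc1ccccc1
Why: Williamson etherification takes the para and one ortho phenol, and the last ortho hydroxyl, hydrogen-bonded to the acetyl group, stays free.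

**Step 3**
Reactants: 5 1-[2,4-bis(benzyloxy)-6-hydroxyphenyl]ethanone
Product: 7 5,7-bis(benzyloxy)-4H-chromen-4-one, via enaminone 6 (not isolated)
Conditions: Me2NCH(OMe)2, toluene, 95 °C; evaporate; conc. HCl, CH2Cl2, 40 °C
Reagents that add atoms: N,N-dimethylformamide dimethyl acetal, COC(OC)N(C)C
Why: Enaminone route to chromones: condensation at the acetyl methyl group, then acid-promoted intramolecular conjugate addition of the free phenol and loss of dimethylamine.

**Step 4**
Reactants: 7 5,7-bis(benzyloxy)-4H-chromen-4-one; 8 4-(benzyloxy)phenylboronic acid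
Product: 9 (2R)-5,7-bis(benzyloxy)-2-[4-(benzyloxy)phenyl]chroman-4-one ((2R)-tri-O-benzylnaringenin)
Conditions: 8 (2 equiv), Pd(OCOCF3)2 (5 mol %), (S)-4-tert-butyl-2-(pyridin-2-yl)-4,5-dihydrooxazole (6 mol %), NH4PF6 (30 mol %), H2O (5 equiv), ClCH2CH2Cl, 60 °C
Reagents that add atoms: none
Why: Catalytic enantioselective conjugate addition of an arylboronic acid to a chromone with a cationic divalent palladium pyridine-oxazoline catalyst; the ligand's tert-butyl group selects the face of aryl-palladium insertion and so sets C2 as R, and near-neutral protonolysis of the palladium enolate avoids ring opening.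

**Step 5**
Reactants: 9 (2R)-tri-O-benzylnaringenin
Product: 10 (2R)-5,7-bis(benzyloxy)-2-[4-(benzyloxy)phenyl]-2H-chromen-4-yl trifluoromethanesulfonate
Conditions: Tf2O (1.3 equiv), 2,6-di-tert-butyl-4-methylpyridine (1.5 equiv), CH2Cl2, −20 to 0 °C; filtration through basic alumina
Reagents that add atoms: trifluoromethanesulfonic anhydride, O=S(=O)(OS(=O)(=O)C(F)(F)F)C(F)(F)F
Why: Enol triflate formation by O-triflation of the electron-rich aryl ketone and loss of a C3 proton to the hindered base; no free enolate forms, so C2 is not exposed to retro-oxa-Michael opening.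

**Step 6**
Reactants: 10 enol triflate
Product: 11 methyl (2R)-5,7-bis(benzyloxy)-2-[4-(benzyloxy)phenyl]-2H-chromene-4-carboxylate
Conditions: CO (1 atm), Pd(OAc)2 (10 mol %), 1,3-bis(diphenylphosphino)propane (12 mol %), Et3N, MeOH–DMF (1:2), 50 °C
Reagents that add atoms: carbon monoxide, [C-]#[O+]; methanol, CO
Why: Palladium-catalysed methoxycarbonylation of an enol triflate (oxidative addition to zerovalent palladium, CO insertion, methanolysis), run at a temperature that should leave the 2H-chromene stereocentre untouched.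

**Step 7**
Reactants: 11 methyl ester
Product: 12 [(2R)-5,7-bis(benzyloxy)-2-[4-(benzyloxy)phenyl]-2H-chromen-4-yl]methanol
Conditions: i-Bu2AlH (2.5 equiv), CH2Cl2, −78 °C; aq. Rochelle salt
Reagents that add atoms: none
Why: 1,2-Reduction of the conjugated ester by the aluminium hydride at low temperature gives the primary allylic alcohol and spares the C3=C4 bond and the benzyl ethers.

**Step 8**
Reactants: 12 chromen-4-ylmethanol; 4 4'-O-benzylapigenin
Product: 13 2-[4-(benzyloxy)phenyl]-7-{[(2R)-5,7-bis(benzyloxy)-2-[4-(benzyloxy)phenyl]-2H-chromen-4-yl]methoxy}-5-hydroxy-4H-chromen-4-one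
Conditions: PPh3, DIAD (1.3 equiv each), THF, 0 °C to rt
Reagents that add atoms: none
Why: Mitsunobu etherification: the acidic 7-OH displaces the primary alkoxyphosphonium in an SN2 sense, while the 5-OH, chelated to the C4'' carbonyl, does not react, so the ether oxygen is O7''.

**Step 9**
Reactants: 13 flavon-7''-yl (2H-chromen-4-yl)methyl ether
Product: 15 8-[(2R,3S)-5,7-bis(benzyloxy)-2-[4-(benzyloxy)phenyl]-4-methylidenechroman-3-yl]-2-[4-(benzyloxy)phenyl]-5,7-dihydroxy-4H-chromen-4-one, via ortho-dienone 14 (not isolated)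
Conditions: PhNEt2 (degassed), BHT, 165–175 °C, sealed tube, Ar, dark, short time; chromatography on Et3N-treated silica, no acid wash
Reagents that add atoms: none
Why: Aromatic Claisen rearrangement: a concerted suprafacial [3,3] shift through a chair-like transition state breaks O7''–CH2 while C3 bonds to C8'' and the C3=C4 π bond moves to exocyclic C4=CH2, after which ortho-dienone 14 tautomerises to the 7''-phenol. The closest known cases are the C8-selective rearrangement of 7-allyloxyflavones and 7-allyloxycoumarins and the rearrangement of cycloalk-1-enylmethyl aryl ethers to 2-(2-methylidenecycloalkyl)phenols; intramolecular delivery lets the hindered aryl–C(sp3) bond between two innately nucleophilic carbons form without halide, metal or oxidant. No ring is closed: the two existing benzopyran systems only become carbon-linked. The new C3 stereocentre (S) is controlled by C2, since the arene is delivered to the face of C3=C4 opposite the C2 aryl group, as in anti additions to flav-3-enes, which gives the 2,3-trans product. The step needs C8'' over C6'' attack, which the higher double-bond character of C7''–C8'' in the benzopyranone favours, and it needs the C2 configuration to survive, hence the lowest temperature that gives conversion, a short time and exclusion of acid and light. The amine solvent also buffers the new phenol against acid-promoted addition to the methylidene group.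

**Step 10**
Reactants: 15 methylidene phenol
Product: 16 triethylammonium 8-[(2R,3S)-5,7-bis(benzyloxy)-2-[4-(benzyloxy)phenyl]-4-methylidenechroman-3-yl]-2-[4-(benzyloxy)phenyl]-5-hydroxy-4-oxo-4H-chromen-7-yl sulfate
Conditions: SO3·NEt3 (5 equiv), Et3N, DMF, 45 °C; chromatography with 1% Et3N
Reagents that add atoms: sulfur trioxide–triethylamine complex, CC[N+](CC)(CC)S(=O)(=O)[O-]
Why: O-Sulfation with a sulfur trioxide–amine complex takes the only unchelated phenol (7''-OH), and the basic medium protects the acid-sensitive methylidene group.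

**Step 11**
Reactants: 16 methylidene sulfate salt
Product: 18 triethylammonium 8-[(2R,3S)-5,7-bis(benzyloxy)-2-[4-(benzyloxy)phenyl]-4-oxochroman-3-yl]-2-[4-(benzyloxy)phenyl]-5-hydroxy-4-oxo-4H-chromen-7-yl sulfate, via 1,2-diol 17 (not isolated)
Conditions: OsO4 (5 mol %), NaIO4 (4 equiv), 2,6-lutidine, dioxane–H2O (3:1), rt; work-up with Et3NH+ HCO3− buffer
Reagents that add atoms: osmium tetroxide, O=[Os](=O)(=O)=O; sodium periodate, [Na+].[O-]I(=O)(=O)=O
Why: Lemieux–Johnson oxidation: the electron-rich 1,1-disubstituted alkene is dihydroxylated and the glycol cleaved to the C4 ketone, while the electron-poor flavone C2''=C3'' bond should react far more slowly and the lutidine buffer keeps C2 and C3 from epimerising.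

**Step 12**
Reactants: 18 tetra-O-benzyl sulfate salt
Product: 20 8-[(2R,3S)-5,7-dihydroxy-2-(4-hydroxyphenyl)-4-oxochroman-3-yl]-5-hydroxy-2-(4-hydroxyphenyl)-4-oxo-4H-chromen-7-yl hydrogen sulfate (CNP0271389.1), via target triethylammonium salt 19 (not isolated)
Conditions: H2 (1 atm), 10% Pd/C (palladium metal on carbon), THF–MeOH, rt; filter; sulfonic acid cation-exchange resin (H+ form), MeOH–H2O, 0 °C; freeze-dry
Reagents that add atoms: none
Why: Neutral catalytic hydrogenolysis removes the four benzyl aryl ethers without touching the aryl sulfate or either stereocentre, and cold cation exchange then gives the hydrogen sulfate.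

**Compound list**
1 | 2',4',6'-trihydroxyacetophenone | CC(=O)c1c(O)cc(O)cc1O | starting material
2 | 4-(benzyloxy)benzoyl chloride | O=C(Cl)c1ccc(OCc2ccccc2)cc1 | starting material
3 | 1-[4-(benzyloxy)phenyl]-3-(2,4,6-trihydroxyphenyl)propane-1,3-dione | O=C(CC(=O)c1ccc(OCc2ccccc2)cc1)c1c(O)cc(O)cc1O | intermediate
4 | 4'-O-benzylapigenin | O=c1cc(-c2ccc(OCc3ccccc3)cc2)oc2cc(O)cc(O)c12 | intermediate
5 | 1-[2,4-bis(benzyloxy)-6-hydroxyphenyl]ethanone | CC(=O)c1c(O)cc(OCc2ccccc2)cc1OCc1ccccc1 | intermediate
6 | (E)-1-[2,4-bis(benzyloxy)-6-hydroxyphenyl]-3-(dimethylamino)prop-2-en-1-one | CN(C)/C=C/C(=O)c1c(O)cc(OCc2ccccc2)cc1OCc1ccccc1 | intermediate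
7 | 5,7-bis(benzyloxy)-4H-chromen-4-one | O=c1ccoc2cc(OCc3ccccc3)cc(OCc3ccccc3)c12 | intermediate
8 | 4-(benzyloxy)phenylboronic acid | OB(O)c1ccc(OCc2ccccc2)cc1 | starting material
9 | (2R)-5,7-bis(benzyloxy)-2-[4-(benzyloxy)phenyl]chroman-4-one | O=C1C[C@H](c2ccc(OCc3ccccc3)cc2)Oc2cc(OCc3ccccc3)cc(OCc3ccccc3)c21 | intermediate
10 | (2R)-5,7-bis(benzyloxy)-2-[4-(benzyloxy)phenyl]-2H-chromen-4-yl trifluoromethanesulfonate | O=S(=O)(OC1=C[C@H](c2ccc(OCc3ccccc3)cc2)Oc2cc(OCc3ccccc3)cc(OCc3ccccc3)c21)C(F)(F)F | intermediate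
11 | methyl (2R)-5,7-bis(benzyloxy)-2-[4-(benzyloxy)phenyl]-2H-chromene-4-carboxylate | COC(=O)C1=C[C@H](c2ccc(OCc3ccccc3)cc2)Oc2cc(OCc3ccccc3)cc(OCc3ccccc3)c21 | intermediate
12 | [(2R)-5,7-bis(benzyloxy)-2-[4-(benzyloxy)phenyl]-2H-chromen-4-yl]methanol | OCC1=C[C@H](c2ccc(OCc3ccccc3)cc2)Oc2cc(OCc3ccccc3)cc(OCc3ccccc3)c21 | intermediate
13 | flavon-7''-yl (2R)-(2H-chromen-4-yl)methyl ether, 5''-OH free | O=c1cc(-c2ccc(OCc3ccccc3)cc2)oc2cc(OCC3=C[C@H](c4ccc(OCc5ccccc5)cc4)Oc4cc(OCc5ccccc5)cc(OCc5ccccc5)c43)cc(O)c12 | intermediate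
14 | ortho-dienone tautomer of 15 (C8'' sp3 and bonded to C3, C7''=O; C8'' drawn as the chair transition state predicts, lost on tautomerisation) | C=C1c2c(OCc3ccccc3)cc(OCc3ccccc3)cc2O[C@@H](c2ccc(OCc3ccccc3)cc2)[C@@H]1[C@@H]4C(=O)C=C(O)C5=C4OC(-c6ccc(OCc7ccccc7)cc6)=CC5=O | intermediate
15 | 8-[(2R,3S)-5,7-bis(benzyloxy)-2-[4-(benzyloxy)phenyl]-4-methylidenechroman-3-yl]-2-[4-(benzyloxy)phenyl]-5,7-dihydroxy-4H-chromen-4-one | C=C1c2c(OCc3ccccc3)cc(OCc3ccccc3)cc2O[C@@H](c2ccc(OCc3ccccc3)cc2)[C@@H]1c1c(O)cc(O)c2c(=O)cc(-c3ccc(OCc4ccccc4)cc3)oc12 | intermediate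
16 | triethylammonium 7''-O-sulfate of 15 | C=C1c2c(OCc3ccccc3)cc(OCc3ccccc3)cc2O[C@@H](c2ccc(OCc3ccccc3)cc2)[C@@H]1c1c(OS(=O)(=O)[O-])cc(O)c2c(=O)cc(-c3ccc(OCc4ccccc4)cc3)oc12.CC[NH+](CC)CC | intermediate
17 | 1,2-diol from 16 (C4 hydroxyl and hydroxymethyl; hydroxyl drawn anti to the C3 flavonyl group, of no consequence) | OC[C@]1(O)c2c(OCc3ccccc3)cc(OCc3ccccc3)cc2O[C@@H](c2ccc(OCc3ccccc3)cc2)[C@@H]1c1c(OS(=O)(=O)[O-])cc(O)c2c(=O)cc(-c3ccc(OCc4ccccc4)cc3)oc12.CC[NH+](CC)CC | intermediate
18 | tetra-O-benzyl target as triethylammonium sulfate, (2R,3S) | O=C1c2c(OCc3ccccc3)cc(OCc3ccccc3)cc2O[C@@H](c2ccc(OCc3ccccc3)cc2)[C@@H]1c1c(OS(=O)(=O)[O-])cc(O)c2c(=O)cc(-c3ccc(OCc4ccccc4)cc3)oc12.CC[NH+](CC)CC | intermediate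
19 | triethylammonium salt of the target | O=C1c2c(O)cc(O)cc2O[C@@H](c2ccc(O)cc2)[C@@H]1c1c(OS(=O)(=O)[O-])cc(O)c2c(=O)cc(-c3ccc(O)cc3)oc12.CC[NH+](CC)CC | intermediate
20 | CNP0271389.1, (2R,3S) | O=C1c2c(O)cc(O)cc2O[C@@H](c2ccc(O)cc2)[C@@H]1c1c(OS(=O)(=O)O)cc(O)c2c(=O)cc(-c3ccc(O)cc3)oc12 | target

**Totals**
Total step count: 12. Longest linear sequence: 11 steps (steps 2 to 12, from compound 1).

**Steps most likely to fail**

Step 9. The 2H-chromene can open reversibly, in a 6π-electrocyclic sense, to an ortho-quinone methide and reclose on either face, so the C2 configuration may erode at the temperature the sigmatropic shift needs. Partial C6'' attack and syn delivery are lesser concerns. A syn-derived cis isomer (2R,3R) would converge to trans by enolisation at C3 once the ketone is unveiled. The fallback places the absolute configuration on the tether carbon, so that 1,3-chirality transfer, not C2 alone, fixes C3. It sets out from 10. Stille coupling with tributyl(1-ethoxyvinyl)stannane (Pd(PPh3)4, LiCl, THF, 60 °C) would give the (2R)-4-(1-ethoxyethenyl)-2H-chromene F1. Mild hydrolysis (pyridinium tosylate, wet acetone, 0 °C) would give the (2R)-4-acetyl-2H-chromene F2. Corey–Bakshi–Shibata reduction with (S)-1-methyl-3,3-diphenyltetrahydro-1H,3H-pyrrolo[1,2-c][1,3,2]oxazaborole and BH3·SMe2 would give the (R)-1-(chromen-4-yl)ethanol F3. Mitsunobu coupling with 4, with inversion, would give the (S)-configured flavon-7''-yl 1-(chromen-4-yl)ethyl ether F4. Heating as in step 9 would give the (2R,3S)-4-[(E)-ethylidene] analogue of 15, F5. The methyl group must point toward C3 to avoid the 5-benzyloxy group, so the tether centre alone dictates the C3 face, which is the face anti to the (2R) aryl group. A C2 epimer formed by ring opening should return through the faster anti transition state, and any cis diastereomer is removed at this stage, not epimerised. Sulfation as in step 10 would give the triethylammonium sulfate F6, and Lemieux–Johnson cleavage of the ethylidene group comes back to the route at 18.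

Step 4. The chromone is electron-rich and its carbonyl is flanked by the 5-benzyloxy group, so aryl-palladium insertion may be slow; protodeboronation of 8 may then outrun addition, or the enantioselectivity may fall short. The fallback sets out from 5. Claisen–Schmidt condensation with purchased 4-(benzyloxy)benzaldehyde (KOH, EtOH) would give the 2'-hydroxychalcone F7. Oxa-Michael ring closure (NaOAc, EtOH, reflux) would give the racemic tri-O-benzylnaringenin F8. Kinetic resolution by asymmetric transfer hydrogenation (RuCl(p-cymene)(TsDPEN), HCO2H–Et3N, with the ligand enantiomer that reduces the (2S) ketone faster) would turn the unwanted enantiomer into the (2S,4S)-cis-flavan-4-ol F9. The unreduced ketone is recovered and comes back to the route at 9.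

Step 10. If sulfation of the hindered 7''-phenol is slow, acid-promoted addition of that hydroxyl across the C4 methylidene group (closure of a dihydrofuran ring) may take over. The fallback reverses the order of the two operations. It sets out from 15. Lemieux–Johnson cleavage under the buffered conditions of step 11 would give the tetra-O-benzyl keto-phenol F10, which has no alkene left to capture the phenol. Any cyclic hemiketal it forms is reversible. Sulfation with SO3·NEt3 and Et3N then comes back to the route at 18.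

**Further compounds**
F1 | step 9 | (2R)-5,7-bis(benzyloxy)-2-[4-(benzyloxy)phenyl]-4-(1-ethoxyethenyl)-2H-chromene | C=C(OCC)C1=C[C@H](c2ccc(OCc3ccccc3)cc2)Oc2cc(OCc3ccccc3)cc(OCc3ccccc3)c21
F2 | step 9 | 1-[(2R)-5,7-bis(benzyloxy)-2-[4-(benzyloxy)phenyl]-2H-chromen-4-yl]ethanone | CC(=O)C1=C[C@H](c2ccc(OCc3ccccc3)cc2)Oc2cc(OCc3ccccc3)cc(OCc3ccccc3)c21
F3 | step 9 | (1R)-1-[(2R)-5,7-bis(benzyloxy)-2-[4-(benzyloxy)phenyl]-2H-chromen-4-yl]ethanol | C[C@@H](O)C1=C[C@H](c2ccc(OCc3ccccc3)cc2)Oc2cc(OCc3ccccc3)cc(OCc3ccccc3)c21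
F4 | step 9 | flavon-7''-yl (1S)-1-[(2R)-2H-chromen-4-yl]ethyl ether, 5''-OH free | O=c1cc(-c2ccc(OCc3ccccc3)cc2)oc2cc(O[C@@H](C)C3=C[C@H](c4ccc(OCc5ccccc5)cc4)Oc4cc(OCc5ccccc5)cc(OCc5ccccc5)c43)cc(O)c12
F5 | step 9 | (2R,3S)-4-[(E)-ethylidene] analogue of 15 | C/C=C1/c2c(OCc3ccccc3)cc(OCc3ccccc3)cc2O[C@@H](c2ccc(OCc3ccccc3)cc2)[C@@H]1c1c(O)cc(O)c2c(=O)cc(-c3ccc(OCc4ccccc4)cc3)oc12
F6 | step 9 | triethylammonium 7''-O-sulfate of F5 | C/C=C1/c2c(OCc3ccccc3)cc(OCc3ccccc3)cc2O[C@@H](c2ccc(OCc3ccccc3)cc2)[C@@H]1c1c(OS(=O)(=O)[O-])cc(O)c2c(=O)cc(-c3ccc(OCc4ccccc4)cc3)oc12.CC[NH+](CC)CC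
F7 | step 4 | (E)-1-[2,4-bis(benzyloxy)-6-hydroxyphenyl]-3-[4-(benzyloxy)phenyl]prop-2-en-1-one | O=C(/C=C/c1ccc(OCc2ccccc2)cc1)c1c(O)cc(OCc2ccccc2)cc1OCc1ccccc1
F8 | step 4 | racemic 5,7-bis(benzyloxy)-2-[4-(benzyloxy)phenyl]chroman-4-one | O=C1CC(c2ccc(OCc3ccccc3)cc2)Oc2cc(OCc3ccccc3)cc(OCc3ccccc3)c21
F9 | step 4 | (2S,4S)-5,7-bis(benzyloxy)-2-[4-(benzyloxy)phenyl]chroman-4-ol | O[C@H]1C[C@@H](c2ccc(OCc3ccccc3)cc2)Oc2cc(OCc3ccccc3)cc(OCc3ccccc3)c21
F10 | step 10 | 8-[(2R,3S)-5,7-bis(benzyloxy)-2-[4-(benzyloxy)phenyl]-4-oxochroman-3-yl]-2-[4-(benzyloxy)phenyl]-5,7-dihydroxy-4H-chromen-4-one | O=C1c2c(OCc3ccccc3)cc(OCc3ccccc3)cc2O[C@@H](c2ccc(OCc3ccccc3)cc2)[C@@H]1c1c(O)cc(O)c2c(=O)cc(-c3ccc(OCc4ccccc4)cc3)oc12
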